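**Retrosynthetic overview**
1. The target is a (2S)-flavan. Ring C is closed last, at C3–C4: the CH2 terminus (C3) of an aryl 1-arylvinyl ether, with O1–C2 already in place, attacks C4 of a ring-A ortho-quinone methide. In the same flask the resulting C2 oxocarbenium ion is reduced enantioselectively (chiral phosphoric acid, Hantzsch ester).
2. Enabling feature: the free C5 hydroxyl of ring A is ortho to C4a, so C4 and O5 can be stored together as a saligenin acetonide (a temporary 1,3-dioxine ring). This ionises to the quinone methide C4=C4a–C5=O, while O1 holds C3 at six-membered-ring distance from C4 and the 2-aryl group stabilises the cation at C2.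
3. C2=C3 comes from Petasis methylenation of the aryl ester formed from the ring-A phenol and the ring-B acid (O1–C2).
4. Ring A comes from symmetric 2,6-dihydroxy-4-methoxybenzaldehyde. Reduction and ketalisation differentiate the two phenols (O5 into the dioxine, O1 free); O-(1,1-dimethylallyl)ation and a Claisen shift then place the prenyl group on C8, ortho to O1.
5. Ring order: rings A and B are bought; the temporary dioxine ring is formed in step 2; ring C is formed in step 9, where the dioxine is opened; desilylation is last.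

Key step: step 9

Assumption: (R)-TRIP is taken to deliver hydride to the Re face of C2 (giving 2S), by analogy with its behaviour towards 2-aryl cyclic iminium ions; if the sense proves opposite, the (S)-acid is used with no other change.

**Step 1**
Reactants: 1 2,4,6-trihydroxybenzaldehyde
Product: 2 2,6-dihydroxy-4-methoxybenzaldehyde
Conditions: MeI (1.0 equiv), K2CO3 (1.0 equiv), DMF, 0 °C to rt
Reagents that add atoms: iodomethane, CI
Why: Williamson O-methylation should occur at the C4 hydroxyl, which is the most acidic and the only one not hydrogen-bonded to the formyl group, so one equivalent of base and electrophile should give the symmetric monoether.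

**Step 2**
Reactants: 2 2,6-dihydroxy-4-methoxybenzaldehyde
Product: 4 7-methoxy-2,2-dimethyl-4H-1,3-benzodioxin-5-ol, via benzylic triol 3 (not isolated)
Conditions: NaBH4, THF/MeOH, −20 °C; AcOH to pH 6, concentrate; then Me2C(OMe)2, PPTS (5 mol %), acetone, 0 °C; Et3N quench
Reagents that add atoms: 2,2-dimethoxypropane, COC(C)(C)OC
Why: Borohydride reduction of the salicylaldehyde followed at once by acid-catalysed transketalisation should tie the benzylic oxygen to one of the two equivalent phenols as the saligenin acetonide, the symmetry of 3 ensuring a single regioisomer and the immediate ring closure protecting the electron-rich benzylic alcohol from self-condensation.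

**Step 3**
Reactants: 5 2-methylbut-3-en-2-ol
Product: 6 tert-butyl 2-methylbut-3-en-2-yl carbonate
Conditions: n-BuLi, THF, −78 °C; Boc2O, −78 °C to rt
Reagents that add atoms: di-tert-butyl dicarbonate, CC(C)(C)OC(=O)OC(=O)OC(C)(C)C
Why: Acylation of the lithium alkoxide of the tertiary allylic alcohol with Boc2O is a standard preparation of tertiary allylic carbonates.

**Step 4**
Reactants: 4 7-methoxy-2,2-dimethyl-4H-1,3-benzodioxin-5-ol; 6 tert-butyl 2-methylbut-3-en-2-yl carbonate
Product: 7 7-methoxy-2,2-dimethyl-5-(2-methylbut-3-en-2-yloxy)-4H-1,3-benzodioxine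
Conditions: Pd(PPh3)4 (2 mol %), THF, 0 °C to rt
Reagents that add atoms: none
Why: Decarboxylative Tsuji–Trost O-allylation with zerovalent palladium should deliver the phenoxide to the more substituted terminus of the 1,1-dimethylallyl palladium cation under kinetic control, giving the tertiary aryl ether under neutral conditions that leave the acetonide intact.

**Step 5**
Reactants: 7 7-methoxy-2,2-dimethyl-5-(2-methylbut-3-en-2-yloxy)-4H-1,3-benzodioxine
Product: 8 7-methoxy-2,2-dimethyl-6-(3-methylbut-2-en-1-yl)-4H-1,3-benzodioxin-5-ol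
Conditions: PhMe, 100 °C, sealed tube, BHT (trace)
Reagents that add atoms: none
Why: The aromatic Claisen rearrangement, a [3,3]-sigmatropic shift accelerated by the gem-dimethyl group, should carry the allyl unit with allylic inversion to the only free ortho position (between the ether oxygen and the methoxy group), which turns the 1,1-dimethylallyl ether into the linear prenyl group and returns the phenol.

**Step 6**
Reactants: 9 2,4-dihydroxybenzoic acid
Product: 11 2,4-bis(tert-butyldimethylsilyloxy)benzoic acid, via silyl ester 10 (not isolated)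
Conditions: TBSCl (3.5 equiv), imidazole, DMF, rt; then AcOH/THF/H2O, 0 °C to rt
Reagents that add atoms: tert-butyldimethylsilyl chloride, CC(C)(C)[Si](C)(C)Cl
Why: Exhaustive silylation followed by selective hydrolysis of the far more labile silyl ester (aryl silyl ethers survive dilute acetic acid) is the standard entry to silyl-protected hydroxybenzoic acids.

**Step 7**
Reactants: 8 7-methoxy-2,2-dimethyl-6-(3-methylbut-2-en-1-yl)-4H-1,3-benzodioxin-5-ol; 11 2,4-bis(tert-butyldimethylsilyloxy)benzoic acid
Product: 12 7-methoxy-2,2-dimethyl-6-(3-methylbut-2-en-1-yl)-4H-1,3-benzodioxin-5-yl 2,4-bis(tert-butyldimethylsilyloxy)benzoate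
Conditions: EDC·HCl (1.5 equiv), DMAP (0.5 equiv), CH2Cl2, rt
Reagents that add atoms: none
Why: Steglich esterification through the N-acylpyridinium ion should acylate the hindered but non-chelated phenol under nearly neutral conditions that spare the acetonide, the silyl ethers and the prenyl group.

**Step 8**
Reactants: 12 7-methoxy-2,2-dimethyl-6-(3-methylbut-2-en-1-yl)-4H-1,3-benzodioxin-5-yl 2,4-bis(tert-butyldimethylsilyloxy)benzoate
Product: 13 5-({1-[2,4-bis(tert-butyldimethylsilyloxy)phenyl]ethenyl}oxy)-7-methoxy-2,2-dimethyl-6-(3-methylbut-2-en-1-yl)-4H-1,3-benzodioxine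
Conditions: Cp2TiMe2 (3 equiv), PhMe/THF, 70 °C, dark; filtration through basic Al2O3
Reagents that add atoms: dimethyltitanocene (Petasis reagent, Cp2TiMe2), C[Ti](C)(C1C=CC=C1)C1C=CC=C1
Why: Petasis methylenation (titanocene methylidene [2+2] addition and cycloreversion, the reactivity by which phenyl benzoate is turned into 1-phenoxy-1-phenylethene) should convert the only carbonyl group into the aryl 1-arylvinyl ether without touching the trisubstituted prenyl alkene, the ketal or the silyl ethers.

**Step 9**
Reactants: 13 5-({1-[2,4-bis(tert-butyldimethylsilyloxy)phenyl]ethenyl}oxy)-7-methoxy-2,2-dimethyl-6-(3-methylbut-2-en-1-yl)-4H-1,3-benzodioxine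
Product: 16 (2S)-2-[2,4-bis(tert-butyldimethylsilyloxy)phenyl]-7-methoxy-8-(3-methylbut-2-en-1-yl)-3,4-dihydro-2H-chromen-5-ol, via ortho-quinone methide 14 (not isolated), via 4H-chromene 15 (not isolated)
Conditions: (R)-TRIP [(R)-3,3'-bis(2,4,6-triisopropylphenyl)-1,1'-binaphthyl-2,2'-diyl hydrogen phosphate] (10 mol %), 5 Å molecular sieves, PhMe (0.01 M), rt to 40 °C; then Hantzsch ester (diethyl 2,6-dimethyl-1,4-dihydropyridine-3,5-dicarboxylate, 1.5 equiv), 0 °C to rt
Reagents that add atoms: none
Why: Proposed new method: the chiral phosphoric acid is expected to protonate the ketal, the C4–O bond ionises with the help of the three ring-A oxygens and acetone is lost to give ortho-quinone methide 14 (C4=C4a–C5=O), whose exocyclic C4 is attacked by the terminal carbon C3 of the tethered vinyl ether; this re-aromatises ring A, frees the C5 hydroxyl and leaves a 2-aryl oxocarbenium ion at C2 that rests as 4H-chromene 15 until the Hantzsch ester is added, when protonation at C3 regenerates the oxocarbenium/chiral phosphate ion pair and hydride is transferred to C2. The closest known reaction types are the phosphoric-acid-catalysed additions of enol ethers and styrenes to ortho-quinone methides released from ortho-hydroxybenzyl alcohols, the Petasis–Ferrier-type closure of an enol ether onto a cation, and the phosphoric acid/Hantzsch ester transfer hydrogenation of benzopyrylium and quinolinium ions; what is new is the intramolecular closure through the C5 oxygen and its coupling to the asymmetric reduction. Ring C is closed by the C3–C4 bond in a 6-(enolendo)-exo-trig mode, that is 6-endo with respect to the vinyl ether, through a chair-like array in which the vinyl ether lies over the face of the quinone methide. The C2 stereocentre is set under catalyst control by hydride delivery to the Re face of the oxocarbenium ion inside the contact ion pair (the Hantzsch N–H hydrogen-bonded to the phosphate), which gives 2S. The step needs C3 to win over all other nucleophiles and hydride to arrive only after ring closure: the O1 tether lets no carbon but C3 reach C4, a [4+2] closure onto the C5 oxygen and attack by the C8 prenyl alkene would both require a meta-bridged ring and are excluded, high dilution suppresses intermolecular arylation, and the reductant is withheld until 14 is consumed so that neither 14 nor the open-chain oxocarbenium ion is reduced.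

**Step 10**
Reactants: 16 (2S)-2-[2,4-bis(tert-butyldimethylsilyloxy)phenyl]-7-methoxy-8-(3-methylbut-2-en-1-yl)-3,4-dihydro-2H-chromen-5-ol
Product: 17 (2S)-2-(2,4-dihydroxyphenyl)-7-methoxy-8-(3-methylbut-2-en-1-yl)-3,4-dihydro-2H-chromen-5-ol
Conditions: TBAF (2.2 equiv), AcOH (2.5 equiv), THF, 0 °C
Reagents that add atoms: none
Why: Fluoride-induced cleavage of the two aryl silyl ethers, buffered with acetic acid so that no free phenoxide para to C2 can open ring C through a quinone methide, should release the target without loss of configuration.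

**Compound list**
1 | 2,4,6-trihydroxybenzaldehyde | O=Cc1c(O)cc(O)cc1O | starting material
2 | 2,6-dihydroxy-4-methoxybenzaldehyde | COc1cc(O)c(C=O)c(O)c1 | intermediate
3 | 2-(hydroxymethyl)-5-methoxybenzene-1,3-diol (benzylic triol, not isolated) | COc1cc(O)c(CO)c(O)c1 | intermediate
4 | 7-methoxy-2,2-dimethyl-4H-1,3-benzodioxin-5-ol | COc1cc(O)c2COC(C)(C)Oc2c1 | intermediate
5 | 2-methylbut-3-en-2-ol | CC(C)(O)C=C | starting material
6 | tert-butyl 2-methylbut-3-en-2-yl carbonate | CC(C)(C)OC(=O)OC(C)(C)C=C | intermediate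
7 | 7-methoxy-2,2-dimethyl-5-(2-methylbut-3-en-2-yloxy)-4H-1,3-benzodioxine | COc1cc(OC(C)(C)C=C)c2COC(C)(C)Oc2c1 | intermediate
8 | 7-methoxy-2,2-dimethyl-6-(3-methylbut-2-en-1-yl)-4H-1,3-benzodioxin-5-ol | COc1cc2OC(C)(C)OCc2c(O)c1CC=C(C)C | intermediate
9 | 2,4-dihydroxybenzoic acid | OC(=O)c1ccc(O)cc1O | starting material
10 | tert-butyldimethylsilyl 2,4-bis(tert-butyldimethylsilyloxy)benzoate (silyl ester, not isolated) | CC(C)(C)[Si](C)(C)OC(=O)c1ccc(O[Si](C)(C)C(C)(C)C)cc1O[Si](C)(C)C(C)(C)C | intermediate
11 | 2,4-bis(tert-butyldimethylsilyloxy)benzoic acid | OC(=O)c1ccc(O[Si](C)(C)C(C)(C)C)cc1O[Si](C)(C)C(C)(C)C | intermediate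
12 | 7-methoxy-2,2-dimethyl-6-(3-methylbut-2-en-1-yl)-4H-1,3-benzodioxin-5-yl 2,4-bis(tert-butyldimethylsilyloxy)benzoate | COc1cc2OC(C)(C)OCc2c(OC(=O)c3ccc(O[Si](C)(C)C(C)(C)C)cc3O[Si](C)(C)C(C)(C)C)c1CC=C(C)C | intermediate
13 | 5-({1-[2,4-bis(tert-butyldimethylsilyloxy)phenyl]ethenyl}oxy)-7-methoxy-2,2-dimethyl-6-(3-methylbut-2-en-1-yl)-4H-1,3-benzodioxine | COc1cc2OC(C)(C)OCc2c(OC(=C)c3ccc(O[Si](C)(C)C(C)(C)C)cc3O[Si](C)(C)C(C)(C)C)c1CC=C(C)C | intermediate
14 | 5-({1-[2,4-bis(tert-butyldimethylsilyloxy)phenyl]ethenyl}oxy)-3-methoxy-6-methylidene-4-(3-methylbut-2-en-1-yl)cyclohexa-2,4-dien-1-one (ortho-quinone methide, not isolated) | C=C1C(=O)C=C(OC)C(CC=C(C)C)=C1OC(=C)c1ccc(O[Si](C)(C)C(C)(C)C)cc1O[Si](C)(C)C(C)(C)C | intermediate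
15 | 2-[2,4-bis(tert-butyldimethylsilyloxy)phenyl]-7-methoxy-8-(3-methylbut-2-en-1-yl)-4H-chromen-5-ol (not isolated) | COc1cc(O)c2c(c1CC=C(C)C)OC(c1ccc(O[Si](C)(C)C(C)(C)C)cc1O[Si](C)(C)C(C)(C)C)=CC2 | intermediate
16 | (2S)-2-[2,4-bis(tert-butyldimethylsilyloxy)phenyl]-7-methoxy-8-(3-methylbut-2-en-1-yl)-3,4-dihydro-2H-chromen-5-ol | COc1cc(O)c2c(c1CC=C(C)C)O[C@H](c1ccc(O[Si](C)(C)C(C)(C)C)cc1O[Si](C)(C)C(C)(C)C)CC2 | intermediate
17 | (2S)-2-(2,4-dihydroxyphenyl)-7-methoxy-8-(3-methylbut-2-en-1-yl)-3,4-dihydro-2H-chromen-5-ol | COc1cc(O)c2c(c1CC=C(C)C)O[C@H](c1ccc(O)cc1O)CC2 | target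

**Count**
Total steps: 10. Longest linear sequence: 8 steps (steps 1, 2, 4, 5, 7, 8, 9, 10).

**Steps most likely to fail**

Step 9 (proposed new method).
- What may go wrong: protonation of the vinyl ether ahead of ketal ionisation (followed by hydrolysis, capture of the open oxocarbenium ion by the prenyl alkene, or its later reduction), and poor facial discrimination in the hydride transfer to the ion pair.
- Fallback (known chemistry): ring C is closed at O1–C2 on a carbinol centre set beforehand. It sets out from 8 and 11 and returns to the route at 17.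
- Acid 11 is treated with MeLi (2.2 equiv, THF, −78 to 0 °C) to give 1-[2,4-bis(tert-butyldimethylsilyloxy)phenyl]ethan-1-one F1, which is converted (LDA, Me3SiCl, THF, −78 °C) into {1-[2,4-bis(tert-butyldimethylsilyloxy)phenyl]ethenyloxy}trimethylsilane F2.
- Lewis-acid opening of acetonide 8 (BF3·OEt2, CH2Cl2, −78 °C) in the presence of F2, a Mukaiyama-type addition to the quinone methide released from 8, should give after aqueous work-up 1-[2,4-bis(tert-butyldimethylsilyloxy)phenyl]-3-[2,6-dihydroxy-4-methoxy-3-(3-methylbut-2-en-1-yl)phenyl]propan-1-one F3.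
- The less hindered phenol (the future O5, next to the ring C–H) is silylated (TBSCl 1.05 equiv, imidazole, CH2Cl2, 0 °C) to give 1-[2,4-bis(tert-butyldimethylsilyloxy)phenyl]-3-[6-(tert-butyldimethylsilyloxy)-2-hydroxy-4-methoxy-3-(3-methylbut-2-en-1-yl)phenyl]propan-1-one F4.
- Corey–Bakshi–Shibata reduction ((S)-2-methyl-CBS-oxazaborolidine, BH3·SMe2, THF, −20 °C) should give (1R)-1-[2,4-bis(tert-butyldimethylsilyloxy)phenyl]-3-[6-(tert-butyldimethylsilyloxy)-2-hydroxy-4-methoxy-3-(3-methylbut-2-en-1-yl)phenyl]propan-1-ol F5.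
- Mitsunobu etherification (PPh3, DIAD, THF, 0 °C) closes ring C with inversion to (2S)-2-[2,4-bis(tert-butyldimethylsilyloxy)phenyl]-5-(tert-butyldimethylsilyloxy)-7-methoxy-8-(3-methylbut-2-en-1-yl)-3,4-dihydro-2H-chromene F6, and desilylation under the conditions of step 10 gives 17.

Step 2.
- What may go wrong: dehydration of the trihydroxybenzyl alcohol to its ortho-quinone methide with self-condensation, or over-reduction of the benzylic position, before the ketal ring closes.
- Fallback: a benzyl alcohol with two free ortho hydroxyls is never formed. It sets out from 2 and returns at 4.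
- Mono-O-allylation of 2 (allyl bromide 1.0 equiv, K2CO3, DMF, rt) gives 2-(allyloxy)-6-hydroxy-4-methoxybenzaldehyde F7.
- NaBH4 reduction (MeOH, 0 °C) gives the less activated, isolable 3-(allyloxy)-2-(hydroxymethyl)-5-methoxyphenol F8.
- Ketalisation (Me2C(OMe)2, PPTS, acetone) gives 5-(allyloxy)-7-methoxy-2,2-dimethyl-4H-1,3-benzodioxine F9, and deallylation (Pd(PPh3)4 cat., morpholine, THF, rt) gives 4.

Step 4.
- What may go wrong: attack of the phenoxide at the unsubstituted allyl terminus, or equilibration of the tertiary ether by re-ionisation, leading to the linear prenyl ether, whose Claisen shift would place a 1,1-dimethylallyl group on the ring.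
- Fallback: the tertiary C–O bond is made by substitution instead of allyl-palladium chemistry. It sets out from 4 and returns at 7.
- Copper-catalysed propargylation of 4 with 3-chloro-3-methylbut-1-yne (CuCl2 cat., DBU, MeCN, 0 °C) gives 7-methoxy-2,2-dimethyl-5-(2-methylbut-3-yn-2-yloxy)-4H-1,3-benzodioxine F10.
- Semi-hydrogenation (H2, Pd/CaCO3 poisoned with Pb(OAc)2, quinoline, EtOAc) gives 7.

**Further compounds**
F1 | step 9 | 1-[2,4-bis(tert-butyldimethylsilyloxy)phenyl]ethan-1-one | CC(=O)c1ccc(O[Si](C)(C)C(C)(C)C)cc1O[Si](C)(C)C(C)(C)C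
F2 | step 9 | {1-[2,4-bis(tert-butyldimethylsilyloxy)phenyl]ethenyloxy}trimethylsilane | C=C(O[Si](C)(C)C)c1ccc(O[Si](C)(C)C(C)(C)C)cc1O[Si](C)(C)C(C)(C)C
F3 | step 9 | 1-[2,4-bis(tert-butyldimethylsilyloxy)phenyl]-3-[2,6-dihydroxy-4-methoxy-3-(3-methylbut-2-en-1-yl)phenyl]propan-1-one | COc1cc(O)c(CCC(=O)c2ccc(O[Si](C)(C)C(C)(C)C)cc2O[Si](C)(C)C(C)(C)C)c(O)c1CC=C(C)C
F4 | step 9 | 1-[2,4-bis(tert-butyldimethylsilyloxy)phenyl]-3-[6-(tert-butyldimethylsilyloxy)-2-hydroxy-4-methoxy-3-(3-methylbut-2-en-1-yl)phenyl]propan-1-one | COc1cc(O[Si](C)(C)C(C)(C)C)c(CCC(=O)c2ccc(O[Si](C)(C)C(C)(C)C)cc2O[Si](C)(C)C(C)(C)C)c(O)c1CC=C(C)C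
F5 | step 9 | (1R)-1-[2,4-bis(tert-butyldimethylsilyloxy)phenyl]-3-[6-(tert-butyldimethylsilyloxy)-2-hydroxy-4-methoxy-3-(3-methylbut-2-en-1-yl)phenyl]propan-1-ol | COc1cc(O[Si](C)(C)C(C)(C)C)c(CC[C@@H](O)c2ccc(O[Si](C)(C)C(C)(C)C)cc2O[Si](C)(C)C(C)(C)C)c(O)c1CC=C(C)C
F6 | step 9 | (2S)-2-[2,4-bis(tert-butyldimethylsilyloxy)phenyl]-5-(tert-butyldimethylsilyloxy)-7-methoxy-8-(3-methylbut-2-en-1-yl)-3,4-dihydro-2H-chromene | COc1cc(O[Si](C)(C)C(C)(C)C)c2c(c1CC=C(C)C)O[C@H](c1ccc(O[Si](C)(C)C(C)(C)C)cc1O[Si](C)(C)C(C)(C)C)CC2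
F7 | step 2 | 2-(allyloxy)-6-hydroxy-4-methoxybenzaldehyde | COc1cc(O)c(C=O)c(OCC=C)c1
F8 | step 2 | 3-(allyloxy)-2-(hydroxymethyl)-5-methoxyphenol | COc1cc(O)c(CO)c(OCC=C)c1
F9 | step 2 | 5-(allyloxy)-7-methoxy-2,2-dimethyl-4H-1,3-benzodioxine | COc1cc(OCC=C)c2COC(C)(C)Oc2c1
F10 | step 4 | 7-methoxy-2,2-dimethyl-5-(2-methylbut-3-yn-2-yloxy)-4H-1,3-benzodioxine | COc1cc(OC(C)(C)C#C)c2COC(C)(C)Oc2c1
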